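**Retrosynthetic overview**
- The C3–OH is installed last, from a C3–iodide on the finished flavone core (iodine–magnesium exchange, borylation, oxidation).
- Key step: ring C is closed by demethylative 6-endo iodocyclization of a pentamethoxyphenyl ynone. The ring oxygen is one of two symmetry-equivalent ortho methoxy groups, so there is no chalcone, no Algar–Flynn–Oyamada oxidation and no regiochemical question.
- The ynone comes from pentamethoxyphenyllithium and a Weinreb ynamide (C4–C4a bond).
- The ynamide comes from 4-ethynylanisole and a carbamoyl chloride.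
- Ring order: rings A and B are bought intact; ring C is the only ring formed.

Assumption: the target has no stereocentre or stereoaxis, so "single enantiomer" needs no stereocontrol, and pentamethoxybenzene is taken as a catalogue compound.

**Step 1**
Reactants: 1 4-ethynylanisole; 2 N-methoxy-N-methylcarbamoyl chloride
Product: 4 N-methoxy-N-methyl-3-(4-methoxyphenyl)prop-2-ynamide, via lithium (4-methoxyphenyl)acetylide 3 (not isolated)
Conditions: n-BuLi, THF, −78 °C, 30 min; then added to 2, −78 °C → rt; aq. NH4Cl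
Reagents that add atoms: n-BuLi, CCCC[Li] (its lithium sits in 3 only)
Why: Acetylide acylation (nucleophilic acyl substitution): the terminal alkyne is fully lithiated and the acetylide displaces chloride from the carbamoyl chloride, which is far more electrophilic than the Weinreb amide being formed, so no second addition occurs.

**Step 2**
Reactants: 5 pentamethoxybenzene; 4 N-methoxy-N-methyl-3-(4-methoxyphenyl)prop-2-ynamide
Product: 8 3-(4-methoxyphenyl)-1-(2,3,4,5,6-pentamethoxyphenyl)prop-2-yn-1-one, via (pentamethoxyphenyl)lithium 6 (not isolated), via lithium hemiaminal alkoxide 7 (not isolated)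
Conditions: n-BuLi, TMEDA, THF, 0 °C, 1 h; then 4, −78 → −30 °C; inverse quench into cold 1 M HCl
Reagents that add atoms: n-BuLi, CCCC[Li] (its lithium sits in 6 and 7 only)
Why: Directed ortho-lithiation followed by Weinreb ketone synthesis: the only ring C–H of 5 lies between two methoxy groups and is removed cleanly, the aryllithium adds 1,2 to the ynamide to give chelated adduct 7 that cannot collapse or over-add before the quench, and the inverse acid quench protonates the released amine before it can add to the ynone.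

**Step 3**
Reactants: 8 3-(4-methoxyphenyl)-1-(2,3,4,5,6-pentamethoxyphenyl)prop-2-yn-1-one
Product: 10 3-iodo-5,6,7,8-tetramethoxy-2-(4-methoxyphenyl)-4H-chromen-4-one, via O-methyloxonium chloride 9 (not isolated)
Conditions: ICl (1.5 equiv), CH2Cl2, −78 °C, 30 min; aq. Na2S2O3
Reagents that add atoms: iodine monochloride (ICl), ClI
Why: Larock-type electrophilic iodocyclization: iodonium activation of the alkyne triggers 6-endo-dig attack by an ortho methoxy oxygen (the two ortho OMe groups are symmetry-equivalent, so only one chromone can form, and the aryl group on the distal alkyne carbon favours 6-endo over 5-exo), then chloride demethylates oxonium 9 by SN2; ring A has no free C–H to iodinate and the anisyl ring is deactivated by conjugation.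

**Step 4**
Reactants: 10 3-iodo-5,6,7,8-tetramethoxy-2-(4-methoxyphenyl)-4H-chromen-4-one
Product: 13 3-hydroxy-5,6,7,8-tetramethoxy-2-(4-methoxyphenyl)-4H-chromen-4-one, via 3-chloromagnesio flavone 11 (not isolated), via dimethyl flavon-3-ylboronate 12 (not isolated)
Conditions: iPrMgCl·LiCl, THF, −40 °C, 30 min; B(OMe)3, −40 → 0 °C; then AcOH, 30% H2O2, 0 °C → rt; 1 M HCl work-up
Reagents that add atoms: iPrMgCl·LiCl, CC(C)[Mg]Cl.[Li+].[Cl-] (magnesium and chlorine sit in 11 only); trimethyl borate B(OMe)3, COB(OC)OC (boron and its methoxy groups sit in 12 only); hydrogen peroxide, OO (supplies the C3 oxygen of 13)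
Why: Halogen–magnesium exchange, borylation and boronate oxidation: iodine–magnesium exchange on this α-iodo vinylogous ester is faster than carbonyl addition at −40 °C, the 3-magnesio species is trapped as boronate 12 before it can β-eliminate the ring oxygen, and peroxide-induced boron-to-oxygen 1,2-migration delivers the C3–OH.

**Compound list**
1 | 4-ethynylanisole | C#Cc1ccc(OC)cc1 | starting material
2 | N-methoxy-N-methylcarbamoyl chloride | CON(C)C(Cl)=O | starting material
3 | lithium (4-methoxyphenyl)acetylide | [Li]C#Cc1ccc(OC)cc1 | intermediate (not isolated)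
4 | N-methoxy-N-methyl-3-(4-methoxyphenyl)prop-2-ynamide | CON(C)C(=O)C#Cc1ccc(OC)cc1 | intermediate
5 | pentamethoxybenzene | COc1cc(OC)c(OC)c(OC)c1OC | starting material
6 | (2,3,4,5,6-pentamethoxyphenyl)lithium | [Li]c1c(OC)c(OC)c(OC)c(OC)c1OC | intermediate (not isolated)
7 | lithium 1-[methoxy(methyl)amino]-3-(4-methoxyphenyl)-1-(2,3,4,5,6-pentamethoxyphenyl)prop-2-yn-1-olate (racemic, centre destroyed on quench) | [Li]OC(C#Cc1ccc(OC)cc1)(N(C)OC)c1c(OC)c(OC)c(OC)c(OC)c1OC | intermediate (not isolated)
8 | 3-(4-methoxyphenyl)-1-(2,3,4,5,6-pentamethoxyphenyl)prop-2-yn-1-one | COc1ccc(C#CC(=O)c2c(OC)c(OC)c(OC)c(OC)c2OC)cc1 | intermediate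
9 | 3-iodo-5,6,7,8-tetramethoxy-2-(4-methoxyphenyl)-1-methyl-4-oxo-4H-chromen-1-ium chloride | C[O+]1C(c2ccc(OC)cc2)=C(I)C(=O)c2c(OC)c(OC)c(OC)c(OC)c21.[Cl-] | intermediate (not isolated)
10 | 3-iodo-5,6,7,8-tetramethoxy-2-(4-methoxyphenyl)-4H-chromen-4-one | COc1ccc(-c2oc3c(OC)c(OC)c(OC)c(OC)c3c(=O)c2I)cc1 | intermediate
11 | [5,6,7,8-tetramethoxy-2-(4-methoxyphenyl)-4-oxo-4H-chromen-3-yl]magnesium chloride | COc1ccc(-c2oc3c(OC)c(OC)c(OC)c(OC)c3c(=O)c2[Mg]Cl)cc1 | intermediate (not isolated)
12 | dimethyl [5,6,7,8-tetramethoxy-2-(4-methoxyphenyl)-4-oxo-4H-chromen-3-yl]boronate | COc1ccc(-c2oc3c(OC)c(OC)c(OC)c(OC)c3c(=O)c2B(OC)OC)cc1 | intermediate (not isolated)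
13 | 3-hydroxy-5,6,7,8-tetramethoxy-2-(4-methoxyphenyl)-4H-chromen-4-one (achiral) | COc1ccc(-c2oc3c(OC)c(OC)c(OC)c(OC)c3c(=O)c2O)cc1 | target

**Totals**
Total step count: 4. Longest linear sequence: 4 steps (1 → 4 → 8 → 10 → 13); from 5 it is 3 steps.

**Three steps most likely to fail**

Step 2. The risk is conjugate addition of aryllithium 6 to the ynamide, or loss of ynone 8 to the released amine. The fallback sets out from 6 (made from 5 as in step 2) and comes back at 8; it reverses the polarity of the ketone-forming bond. 6 is quenched with DMF (THF, −78 → 0 °C) to give the lithium hemiaminal alkoxide lithium (dimethylamino)(2,3,4,5,6-pentamethoxyphenyl)methanolate F1. Dilute HCl work-up collapses it to 2,3,4,5,6-pentamethoxybenzaldehyde F2. Lithium acetylide 3 (from 1 and n-BuLi as in step 1) adds to F2 at −78 °C, and a water quench gives racemic 3-(4-methoxyphenyl)-1-(2,3,4,5,6-pentamethoxyphenyl)prop-2-yn-1-ol F3, whose stereocentre is erased in the next operation. MnO2 in CH2Cl2 at rt oxidises this benzylic, propargylic alcohol to 8.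

Step 3. The risks are 5-exo closure, ICl addition across the alkyne, or iodination of the anisyl ring; the 2,6-disubstituted aryl ketone is also twisted, which may slow the closure. The fallback sets out from 8 and comes back at 12; it replaces electrophilic activation of the alkyne by unmasking the phenol and closing the ring by oxa-Michael addition. BCl3 (1.1 equiv, CH2Cl2, −78 → 0 °C) cleaves one of the two equivalent ketone-chelated ortho methyl ethers to give dichloro{3,4,5,6-tetramethoxy-2-[3-(4-methoxyphenyl)prop-2-ynoyl]phenoxy}borane F4. Aqueous work-up hydrolyses it to 1-(2-hydroxy-3,4,5,6-tetramethoxyphenyl)-3-(4-methoxyphenyl)prop-2-yn-1-one F5. Et2NH in DMF at rt adds to the ynone first, so only the six-membered ring can close, and gives tangeretin F6; any β-chlorovinyl ketone from HCl addition converges on the same product by addition–elimination. LDA (THF, −78 °C) removes the C3–H to give [5,6,7,8-tetramethoxy-2-(4-methoxyphenyl)-4-oxo-4H-chromen-3-yl]lithium F7, and B(OMe)3 traps it as boronate 12. The AcOH/H2O2 stage of step 4 then gives 13 without passing through iodide 10.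

Step 4. The risks are ring opening of the 3-magnesio flavone 11 by β-elimination of the ring oxygen, or addition of the Grignard reagent to the pyranone. The fallback sets out from 10 and comes back at 13; it brings in the oxygen as a nucleophile and uses no carbanion. Ullmann-type C–O coupling of 10 with benzyl alcohol (CuI, 3,4,7,8-tetramethyl-1,10-phenanthroline, Cs2CO3, toluene, 90 °C) gives 3-(benzyloxy)-5,6,7,8-tetramethoxy-2-(4-methoxyphenyl)-4H-chromen-4-one F8. Hydrogenolysis (H2 1 atm, Pd/C, EtOAc, rt) removes the benzyl group to give 13.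

**Further compounds**
F1 | step 2 | lithium (dimethylamino)(2,3,4,5,6-pentamethoxyphenyl)methanolate (racemic, not isolated) | [Li]OC(N(C)C)c1c(OC)c(OC)c(OC)c(OC)c1OC
F2 | step 2 | 2,3,4,5,6-pentamethoxybenzaldehyde | O=Cc1c(OC)c(OC)c(OC)c(OC)c1OC
F3 | step 2 | racemic 3-(4-methoxyphenyl)-1-(2,3,4,5,6-pentamethoxyphenyl)prop-2-yn-1-ol | COc1ccc(C#CC(O)c2c(OC)c(OC)c(OC)c(OC)c2OC)cc1
F4 | step 3 | dichloro{3,4,5,6-tetramethoxy-2-[3-(4-methoxyphenyl)prop-2-ynoyl]phenoxy}borane (not isolated) | COc1ccc(C#CC(=O)c2c(OB(Cl)Cl)c(OC)c(OC)c(OC)c2OC)cc1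
F5 | step 3 | 1-(2-hydroxy-3,4,5,6-tetramethoxyphenyl)-3-(4-methoxyphenyl)prop-2-yn-1-one | COc1ccc(C#CC(=O)c2c(O)c(OC)c(OC)c(OC)c2OC)cc1
F6 | step 3 | tangeretin, 5,6,7,8-tetramethoxy-2-(4-methoxyphenyl)-4H-chromen-4-one | COc1ccc(-c2cc(=O)c3c(OC)c(OC)c(OC)c(OC)c3o2)cc1
F7 | step 3 | [5,6,7,8-tetramethoxy-2-(4-methoxyphenyl)-4-oxo-4H-chromen-3-yl]lithium (not isolated) | COc1ccc(-c2oc3c(OC)c(OC)c(OC)c(OC)c3c(=O)c2[Li])cc1
F8 | step 4 | 3-(benzyloxy)-5,6,7,8-tetramethoxy-2-(4-methoxyphenyl)-4H-chromen-4-one | COc1ccc(-c2oc3c(OC)c(OC)c(OC)c(OC)c3c(=O)c2OCc2ccccc2)cc1
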